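**Plan**

- Retrosynthesis: the C8/C9 esters and the C14 oxidation level are removed first, then the lactone C12–O bond. One event then cuts C11–C12 and C6–C7 together (CO2 plus an allene–aldehyde), which opens the ten-membered ring. The open chain is cut at C9–C10 (alkenylmagnesium + α-alkoxy aldehyde) and at C3–C4 (Sonogashira).
- Enabling feature: the exocyclic C11=C13 methylene sits between the carboxyl carbon C12 and ring carbon C7, so it is the retron of a terminal allene C7=C11=C13 on C8. CO2 enters at the central carbon C11 and the resulting 2-carboxyallyl nickel adds through C7 to the C6 aldehyde beside the C4–C5 epoxide. The cis C1=C10 alkene and the two cis epoxides fold the chain for closure of ring C1–C10.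
- Forward: alkenyl iodide 13 (C1–C6, C10, C14) and allenyl aldehyde 19 (C7–C9, C11, C13) are joined at C9–C10. The second epoxide is installed, ring C1–C10 closes in the key step, the lactone ring follows, then the side chains and C14 oxidation.
- Stereochemistry: three Sharpless epoxidations with D-(−)-tartrate (C2/C3, C4/C5, C8) and one with L-(+)-tartrate (side chain); C9 by chelation control from C8; C6/C7 by the chair transition state of the key step under macrocyclic control. Alkene geometries come from trans-hydroalumination, Lindlar reduction and the iodo-Wittig reaction.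

Key step: step 20

Remark: locants C1–C15 are those of the germacrane skeleton of 40 (ring C1–C10, C11–C13 on C7, C14 on C10, C15 on C4), α/β refer to the usual drawing with H-7 α, the SMILES of 27 omits the DBU ligands, and 17 is carried as a mixture of epimers at the acetal carbon.

**Route**

Step 1
Reactants: 1 but-2-yn-1-ol
Product: 2 (Z)-3-iodobut-2-en-1-ol
Conditions: NaAlH2(OCH2CH2OMe)2, Et2O, 0 °C → rt; then I2, THF, −78 → 0 °C
Reagents that add atoms: iodine, II
Why: hydroxyl-directed trans-hydroalumination puts aluminium on the methyl-bearing carbon anti to the delivered hydride and iodinolysis goes with retention, so the Z iodide (later the cis relation of C3 and C6 across C4–C5) should result.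

Step 2
Reactants: 2 (Z)-3-iodobut-2-en-1-ol
Product: 3 (Z)-tert-butyl[(3-iodobut-2-en-1-yl)oxy]dimethylsilane
Conditions: TBSCl, imidazole, DMF, rt
Reagents that add atoms: tert-butyldimethylsilyl chloride, CC(C)(C)[Si](C)(C)Cl
Why: standard silylation of a primary alcohol protects the later C6 oxygen.

Step 3
Reactants: 3 (Z)-tert-butyl[(3-iodobut-2-en-1-yl)oxy]dimethylsilane; 4 prop-2-yn-1-ol
Product: 5 (Z)-6-[(tert-butyldimethylsilyl)oxy]-4-methylhex-4-en-2-yn-1-ol
Conditions: PdCl2(PPh3)2 (cat.), CuI (cat.), Et3N, THF, rt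
Reagents that add atoms: none
Why: Sonogashira coupling of an alkenyl iodide forms the C3–C4 bond with retention of the Z geometry.

Step 4
Reactants: 5 (Z)-6-[(tert-butyldimethylsilyl)oxy]-4-methylhex-4-en-2-yn-1-ol
Product: 6 (2Z,4Z)-6-[(tert-butyldimethylsilyl)oxy]-4-methylhexa-2,4-dien-1-ol
Conditions: H2 (1 atm), Pd/CaCO3 poisoned with Pb(OAc)2, quinoline, EtOAc, rt
Reagents that add atoms: none
Why: Lindlar syn semihydrogenation of the alkyne should give the (2Z) alkene that becomes the cis-2,3-epoxide.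

Step 5
Reactants: 6 (2Z,4Z)-6-[(tert-butyldimethylsilyl)oxy]-4-methylhexa-2,4-dien-1-ol
Product: 7 {(2R,3S)-3-[(Z)-4-[(tert-butyldimethylsilyl)oxy]but-2-en-2-yl]oxiran-2-yl}methanol
Conditions: Ti(OiPr)4, D-(−)-diisopropyl tartrate, tBuOOH, 4 Å MS, CH2Cl2, −25 °C
Reagents that add atoms: tert-butyl hydroperoxide, CC(C)(C)OO
Why: Sharpless asymmetric epoxidation acts only on the alkene of the free allylic alcohol, and the D-(−)-tartrate ligand should deliver oxygen to the face that gives the (2R,3S) cis-epoxide (C2 and C3 of the target).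

Step 6
Reactants: 7 {(2R,3S)-3-[(Z)-4-[(tert-butyldimethylsilyl)oxy]but-2-en-2-yl]oxiran-2-yl}methanol
Product: 8 (2S,3S)-3-[(Z)-4-[(tert-butyldimethylsilyl)oxy]but-2-en-2-yl]oxirane-2-carbaldehyde
Conditions: Dess–Martin periodinane, NaHCO3, CH2Cl2, 0 °C
Reagents that add atoms: none
Why: buffered Dess–Martin oxidation gives the cis-epoxy aldehyde without epimerisation (the descriptor at C2 changes only through priority).

Step 7
Reactants: 8 (2S,3S)-3-[(Z)-4-[(tert-butyldimethylsilyl)oxy]but-2-en-2-yl]oxirane-2-carbaldehyde; 9 ethyl (triphenylphosphoranylidene)acetate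
Product: 11 ethyl (Z)-α-iodoenoate (C1–C6 chain), via iodo ylide 10 (not isolated)
Conditions: 9, N-iodosuccinimide, CH2Cl2, −20 °C; then 8, −20 °C → rt
Reagents that add atoms: N-iodosuccinimide, O=C1CCC(=O)N1I
Why: the stabilised ylide is iodinated in the flask and the α-iodo ylide undergoes a Wittig reaction that places the ester trans to C2, which should give the (Z)-α-iodoenoate whose iodine marks the later C9–C10 bond.

Step 8
Reactants: 11 ethyl (Z)-α-iodoenoate
Product: 12 (Z)-2-iodoallylic alcohol (C14–OH)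
Conditions: iBu2AlH (2.2 equiv), CH2Cl2, −78 °C
Reagents that add atoms: none
Why: 1,2-reduction of the enoate at low temperature gives the C14 allylic alcohol and leaves the epoxide, the alkenyl iodide and the silyl ether untouched.

Step 9
Reactants: 12 (Z)-2-iodoallylic alcohol
Product: 13 alkenyl iodide (14-OTBDPS, 6-OTBS)
Conditions: TBDPSCl, imidazole, DMF, 0 °C → rt
Reagents that add atoms: tert-butyldiphenylsilyl chloride, CC(C)(C)[Si](Cl)(c1ccccc1)c1ccccc1
Why: silylation gives a robust C14 ether that survives the later selective cleavage of the C6 TBS ether.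

Step 10
Reactants: 14 (E)-pent-2-en-4-yn-1-ol
Product: 15 [(2R,3R)-3-ethynyloxiran-2-yl]methanol
Conditions: Ti(OiPr)4, D-(−)-diisopropyl tartrate, tBuOOH, 4 Å MS, CH2Cl2, −20 °C
Reagents that add atoms: tert-butyl hydroperoxide, CC(C)(C)OO
Why: Sharpless asymmetric epoxidation of the E allylic alcohol with the D-(−)-tartrate ligand should give the (2R,3R) epoxide, whose C2 becomes C8 of the target.

Step 11
Reactants: 15 [(2R,3R)-3-ethynyloxiran-2-yl]methanol
Product: 16 (S)-penta-3,4-diene-1,2-diol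
Conditions: Pd2(dba)3·CHCl3 (cat.), P(nBu)3, HCO2H, Et3N, THF, rt
Reagents that add atoms: none
Why: zerovalent palladium opens the propargylic epoxide in an SN2′ sense and formate delivers hydride (palladium-catalysed formate hydrogenolysis of propargylic electrophiles) to give the terminal allene, while the C–O bond at C8 is untouched so its configuration is kept.

Step 12
Reactants: 16 (S)-penta-3,4-diene-1,2-diol
Product: 17 (4S)-2-(4-methoxyphenyl)-4-(propa-1,2-dien-1-yl)-1,3-dioxolane
Conditions: 4-methoxybenzaldehyde dimethyl acetal, PPTS (cat.), CH2Cl2, rt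
Reagents that add atoms: 4-methoxybenzaldehyde dimethyl acetal, COc1ccc(cc1)C(OC)OC
Why: acid-catalysed transacetalisation ties both hydroxyls into the 4-methoxybenzylidene acetal.

Step 13
Reactants: 17 (4S)-2-(4-methoxyphenyl)-4-(propa-1,2-dien-1-yl)-1,3-dioxolane
Product: 18 (S)-2-[(4-methoxybenzyl)oxy]penta-3,4-dien-1-ol
Conditions: iBu2AlH, CH2Cl2, −78 → 0 °C
Reagents that add atoms: none
Why: in the reductive acetal opening aluminium binds the less hindered primary oxygen, so hydride cleaves that C–O bond and the PMB ether stays on the secondary oxygen (C8).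

Step 14
Reactants: 18 (S)-2-[(4-methoxybenzyl)oxy]penta-3,4-dien-1-ol
Product: 19 (S)-2-[(4-methoxybenzyl)oxy]penta-3,4-dienal
Conditions: Dess–Martin periodinane, NaHCO3, CH2Cl2, 0 °C; used at once
Reagents that add atoms: none
Why: neutral Dess–Martin oxidation gives the α-alkoxy aldehyde, which is used crude to avoid isomerisation of the allenyl α-centre.

Step 15
Reactants: 13 alkenyl iodide (14-OTBDPS, 6-OTBS); 19 (S)-2-[(4-methoxybenzyl)oxy]penta-3,4-dienal
Product: 22 seco-alcohol (C9–OH), via alkenyllithium 20 (not isolated), via alkenylmagnesium bromide 21 (not isolated)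
Conditions: 13, tBuLi (2.1 equiv), Et2O, −78 °C; MgBr2·OEt2; then 19 premixed with MgBr2·OEt2 in CH2Cl2, −78 °C; H2O
Reagents that add atoms: none
Why: iodine–lithium exchange and transmetalation give a configurationally stable alkenylmagnesium reagent that adds to the α-alkoxy aldehyde through the Cram chelate (magnesium bridging the aldehyde and PMB ether oxygens) from the face opposite the allenyl group, which should form the C9–C10 bond and set the 8,9-syn (9S) carbinol.

Step 16
Reactants: 22 seco-alcohol (C9–OH)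
Product: 23 seco-silyl ether (9-OTBS)
Conditions: TBSOTf, 2,6-lutidine, CH2Cl2, −78 °C
Reagents that add atoms: tert-butyldimethylsilyl trifluoromethanesulfonate, CC(C)(C)[Si](C)(C)OS(=O)(=O)C(F)(F)F
Why: silyl triflate with a hindered base silylates the hindered allylic alcohol at low temperature, so that no allylic ester is present in the nickel step.

Step 17
Reactants: 23 seco-silyl ether (9-OTBS)
Product: 24 seco-allylic alcohol (C6–OH)
Conditions: HF·pyridine, pyridine, THF, 0 °C
Reagents that add atoms: none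
Why: under buffered HF·pyridine the primary allylic TBS ether should be cleaved much faster than the hindered secondary TBS ether and the TBDPS ether.

Step 18
Reactants: 24 seco-allylic alcohol (C6–OH)
Product: 25 diepoxy alcohol
Conditions: Ti(OiPr)4, D-(−)-diisopropyl tartrate, tBuOOH, 4 Å MS, CH2Cl2, −20 °C
Reagents that add atoms: tert-butyl hydroperoxide, CC(C)(C)OO
Why: the only free allylic alcohol is at C6, so Sharpless asymmetric epoxidation takes place at the (Z) C4=C5 alkene, and reagent control by D-(−)-tartrate should give the (4R,5R) cis-epoxide and turn any minor enantiomer from step 5 into a separable diastereomer.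

Step 19
Reactants: 25 diepoxy alcohol
Product: 26 seco-aldehyde
Conditions: Dess–Martin periodinane, NaHCO3, CH2Cl2, 0 °C
Reagents that add atoms: none
Why: buffered Dess–Martin oxidation gives the α,β-epoxy aldehyde without touching the epoxides, the allene or the ethers.

Step 20
Reactants: 26 seco-aldehyde
Product: 28 macrocyclic hydroxy acid, via nickelalactone 27 (not isolated)
Conditions: Ni(cod)2 (1.2 equiv) and DBU (2.5 equiv) in THF added over 4 h to 26 (0.003 M) in CO2-saturated THF (1 atm), 0 °C → rt; then sat. aq. NH4Cl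
Reagents that add atoms: carbon dioxide, O=C=O
Why: Proposed new method: zerovalent nickel carrying DBU should couple CO2 oxidatively with the terminal C11=C13 bond of the allene (C11–C12 bond) to give nickelalactone 27, a 2-carboxylato allylnickel species of divalent nickel, whose allyl unit should then add through C7 to the C6 aldehyde in a six-membered chair transition state (C6–C7 bond), and protonation of the nickel alkoxide carboxylate gives 28. The closest known reaction types are the nickel-mediated sequential addition of CO2 and an aldehyde to a terminal allene in its intermolecular form and the intramolecular Nozaki–Hiyama–Kishi (Barbier) allylation of aldehydes by 2-(alkoxycarbonyl)allyl metals, which closes ten-membered germacranolide rings. The ten-membered carbocycle C1–C10 closes by a 10-exo-trig attack of the allyl γ-carbon C7 on the aldehyde (SE2′ at the allylmetal), while the lactone ring is not closed here but is fully set up, since C12 arrives as the carboxylate on C11 next to the new C6 alkoxide. C6 and C7 are formed together: the more stable syn allylnickel (C8 cis to the carboxylate) in the chair should give the 6,7-anti (trans-lactone) relationship, and the aldehyde face should be fixed by macrocyclic control, the chain being pre-bent by the cis C1=C10 alkene and the two cis epoxides and nickel bridging the aldehyde and C4–C5 epoxide oxygens, so that C6–O ends on the face opposite to the C4–C5 epoxide oxygen (6S,7S in 28). The step needs chemoselectivity for the allene over the C1=C10/C2–C3 alkenyl epoxide and γ-regioselectivity, which should be secured by the much higher affinity of amidine-ligated zerovalent nickel for a terminal allene under CO2 than for a hindered trisubstituted alkene, by keeping every allylic and allenylic oxygen as an ether, by slow addition of the nickel so that none is left free, and by the carboxylate chelate that holds nickel at C13.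

Step 21
Reactants: 28 macrocyclic hydroxy acid
Product: 29 lactone (8-OPMB, 9-OTBS, 14-OTBDPS)
Conditions: DCC, DMAP (cat.), CH2Cl2, 0 °C → rt
Reagents that add atoms: none
Why: carbodiimide activation of the acrylic acid and attack of the γ-hydroxyl (5-exo-trig lactonisation) should close the trans-fused α-methylene-γ-butyrolactone without change at any stereocentre.

Step 22
Reactants: 30 angelic acid [(Z)-2-methylbut-2-enoic acid]
Product: 31 (Z)-2-methylbut-2-en-1-ol
Conditions: LiAlH4, Et2O, 0 °C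
Reagents that add atoms: none
Why: hydride reduction of the acid gives the allylic alcohol with the Z geometry retained.

Step 23
Reactants: 31 (Z)-2-methylbut-2-en-1-ol
Product: 32 [(2S,3R)-2,3-dimethyloxiran-2-yl]methanol
Conditions: Ti(OiPr)4, L-(+)-diethyl tartrate, tBuOOH, 4 Å MS, CH2Cl2, −20 °C
Reagents that add atoms: tert-butyl hydroperoxide, CC(C)(C)OO
Why: Sharpless asymmetric epoxidation with the L-(+)-tartrate ligand should deliver oxygen to the face that gives the (2S,3R) epoxy alcohol, the precursor of the (2R,3R) acid.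

Step 24
Reactants: 32 [(2S,3R)-2,3-dimethyloxiran-2-yl]methanol
Product: 33 (2R,3R)-2,3-dimethyloxirane-2-carboxylic acid
Conditions: RuCl3 (cat.), NaIO4, CCl4/MeCN/H2O, rt
Reagents that add atoms: water, O; sodium periodate, [Na+].[O-]I(=O)(=O)=O
Why: RuO4 generated in the flask oxidises the primary alcohol to the acid without opening the epoxide, and neither stereocentre is touched.

Step 25
Reactants: 29 lactone (8-OPMB, 9-OTBS, 14-OTBDPS)
Product: 34 C8 alcohol
Conditions: DDQ, CH2Cl2/pH 7 buffer, 0 °C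
Reagents that add atoms: none
Why: oxidative cleavage of the PMB ether by DDQ under buffered conditions frees the C8 hydroxyl and leaves silyl ethers, epoxides and the methylene lactone intact.

Step 26
Reactants: 34 C8 alcohol; 33 (2R,3R)-2,3-dimethyloxirane-2-carboxylic acid
Product: 36 C8 epoxyangelate, via mixed anhydride 35 (not isolated)
Conditions: 33, 2,4,6-trichlorobenzoyl chloride, Et3N, THF, rt; then 34, DMAP, toluene, rt
Reagents that add atoms: none
Why: Yamaguchi esterification through the mixed anhydride acylates the hindered secondary alcohol with retention at C8 and without touching the stereocentres of the acid.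

Step 27
Reactants: 36 C8 epoxyangelate
Product: 37 diol (C9–OH, C14–OH)
Conditions: TBAF, AcOH (1:1), THF, 0 °C → rt
Reagents that add atoms: none
Why: acetic acid-buffered fluoride removes both silyl ethers while suppressing acyl migration and attack on the epoxides or the methylene lactone.

Step 28
Reactants: 37 diol (C9–OH, C14–OH)
Product: 38 enal (C14 aldehyde)
Conditions: TEMPO (cat.), PhI(OAc)2, CH2Cl2, rt
Reagents that add atoms: none
Why: the oxoammonium oxidation is selective for the primary allylic alcohol over the hindered secondary one and stops at the aldehyde.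

Step 29
Reactants: 38 enal (C14 aldehyde)
Product: 39 acetate enal
Conditions: Ac2O, pyridine, DMAP (cat.), CH2Cl2, 0 °C
Reagents that add atoms: acetic anhydride, CC(=O)OC(C)=O
Why: standard acetylation of the remaining C9 hydroxyl installs the acetate with retention.

Step 30
Reactants: 39 acetate enal
Product: 40 target
Conditions: NaClO2, NaH2PO4, 2-methylbut-2-ene, tBuOH/H2O, 0 °C → rt
Reagents that add atoms: sodium chlorite, [Na+].[O-]Cl=O
Why: Pinnick oxidation converts the α,β-unsaturated aldehyde to the acid under buffered conditions that spare the epoxides, both esters and the methylene lactone, with the alkene scavenger removing hypochlorite.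

**Compound list**

1 | but-2-yn-1-ol | CC#CCO | starting material
2 | (Z)-3-iodobut-2-en-1-ol | I/C(C)=C\CO | intermediate
3 | (Z)-tert-butyl[(3-iodobut-2-en-1-yl)oxy]dimethylsilane | I/C(C)=C\CO[Si](C)(C)C(C)(C)C | intermediate
4 | prop-2-yn-1-ol | C#CCO | starting material
5 | (Z)-6-[(tert-butyldimethylsilyl)oxy]-4-methylhex-4-en-2-yn-1-ol | OCC#C/C(C)=C\CO[Si](C)(C)C(C)(C)C | intermediate
6 | (2Z,4Z)-6-[(tert-butyldimethylsilyl)oxy]-4-methylhexa-2,4-dien-1-ol | OC/C=C\C(C)=C/CO[Si](C)(C)C(C)(C)C | intermediate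
7 | {(2R,3S)-3-[(Z)-4-[(tert-butyldimethylsilyl)oxy]but-2-en-2-yl]oxiran-2-yl}methanol | OC[C@H]1O[C@H]1/C(C)=C\CO[Si](C)(C)C(C)(C)C | intermediate
8 | (2S,3S)-3-[(Z)-4-[(tert-butyldimethylsilyl)oxy]but-2-en-2-yl]oxirane-2-carbaldehyde | O=C[C@H]1O[C@H]1/C(C)=C\CO[Si](C)(C)C(C)(C)C | intermediate
9 | ethyl (triphenylphosphoranylidene)acetate | CCOC(=O)C=P(c1ccccc1)(c1ccccc1)c1ccccc1 | starting material
10 | iodo ylide, ethyl iodo(triphenylphosphoranylidene)acetate (not isolated) | CCOC(=O)C(I)=P(c1ccccc1)(c1ccccc1)c1ccccc1 | intermediate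
11 | ethyl (Z)-2-iodo-3-{(2R,3S)-3-[(Z)-4-[(tert-butyldimethylsilyl)oxy]but-2-en-2-yl]oxiran-2-yl}prop-2-enoate | I/C(C(=O)OCC)=C\[C@H]1O[C@H]1/C(C)=C\CO[Si](C)(C)C(C)(C)C | intermediate
12 | (Z)-2-iodo-3-{(2R,3S)-3-[(Z)-4-[(tert-butyldimethylsilyl)oxy]but-2-en-2-yl]oxiran-2-yl}prop-2-en-1-ol | I/C(CO)=C\[C@H]1O[C@H]1/C(C)=C\CO[Si](C)(C)C(C)(C)C | intermediate
13 | alkenyl iodide: tert-butyldiphenylsilyl ether of 12 (14-OTBDPS, 6-OTBS, (2R,3S)-cis-epoxide, 1(10)Z, 4Z) | I/C(CO[Si](c1ccccc1)(c1ccccc1)C(C)(C)C)=C\[C@H]1O[C@H]1/C(C)=C\CO[Si](C)(C)C(C)(C)C | intermediate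
14 | (E)-pent-2-en-4-yn-1-ol | OC/C=C/C#C | starting material
15 | [(2R,3R)-3-ethynyloxiran-2-yl]methanol | OC[C@H]1O[C@@H]1C#C | intermediate
16 | (S)-penta-3,4-diene-1,2-diol | OC[C@@H](O)C=C=C | intermediate
17 | (4S)-2-(4-methoxyphenyl)-4-(propa-1,2-dien-1-yl)-1,3-dioxolane (acetal epimers) | COc1ccc(cc1)C1OC[C@@H](O1)C=C=C | intermediate
18 | (S)-2-[(4-methoxybenzyl)oxy]penta-3,4-dien-1-ol | OC[C@@H](OCc1ccc(OC)cc1)C=C=C | intermediate
19 | (S)-2-[(4-methoxybenzyl)oxy]penta-3,4-dienal | O=C[C@@H](OCc1ccc(OC)cc1)C=C=C | intermediate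
20 | alkenyllithium from 13 (lithium in place of iodine, geometry retained; not isolated) | [Li]/C(CO[Si](c1ccccc1)(c1ccccc1)C(C)(C)C)=C\[C@H]1O[C@H]1/C(C)=C\CO[Si](C)(C)C(C)(C)C | intermediate
21 | alkenylmagnesium bromide from 13 (not isolated) | Br[Mg]/C(CO[Si](c1ccccc1)(c1ccccc1)C(C)(C)C)=C\[C@H]1O[C@H]1/C(C)=C\CO[Si](C)(C)C(C)(C)C | intermediate
22 | seco-alcohol: (2R,3S,8S,9S), 8-OPMB, 9-OH, 14-OTBDPS, 6-OTBS, 2,3-cis-epoxide, 1(10)Z, 4Z, terminal allene C7=C11=C13 | C=C=C[C@H](OCc1ccc(OC)cc1)[C@@H](O)/C(CO[Si](c1ccccc1)(c1ccccc1)C(C)(C)C)=C\[C@H]1O[C@H]1/C(C)=C\CO[Si](C)(C)C(C)(C)C | intermediate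
23 | seco-silyl ether: 9-O-TBS ether of 22 | C=C=C[C@H](OCc1ccc(OC)cc1)[C@@H](O[Si](C)(C)C(C)(C)C)/C(CO[Si](c1ccccc1)(c1ccccc1)C(C)(C)C)=C\[C@H]1O[C@H]1/C(C)=C\CO[Si](C)(C)C(C)(C)C | intermediate
24 | seco-allylic alcohol: 23 with free C6 hydroxyl | C=C=C[C@H](OCc1ccc(OC)cc1)[C@@H](O[Si](C)(C)C(C)(C)C)/C(CO[Si](c1ccccc1)(c1ccccc1)C(C)(C)C)=C\[C@H]1O[C@H]1/C(C)=C\CO | intermediate
25 | diepoxy alcohol: (2R,3R,4R,5R,8S,9S), 2,3- and 4,5-cis-epoxides, C6–OH | C=C=C[C@H](OCc1ccc(OC)cc1)[C@@H](O[Si](C)(C)C(C)(C)C)/C(CO[Si](c1ccccc1)(c1ccccc1)C(C)(C)C)=C\[C@H]1O[C@H]1[C@]1(C)O[C@@H]1CO | intermediate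
26 | seco-aldehyde: C6 aldehyde of 25, (2R,3R,4S,5S,8S,9S) by priority change only | C=C=C[C@H](OCc1ccc(OC)cc1)[C@@H](O[Si](C)(C)C(C)(C)C)/C(CO[Si](c1ccccc1)(c1ccccc1)C(C)(C)C)=C\[C@H]1O[C@H]1[C@]1(C)O[C@@H]1C=O | intermediate
27 | nickelalactone: 4-alkylidene-1-oxa-2-nickelacyclopentan-5-one from 26, C8 cis to the carboxylate (not isolated) | O=C1O[Ni]C/C1=C/[C@H](OCc1ccc(OC)cc1)[C@@H](O[Si](C)(C)C(C)(C)C)/C(CO[Si](c1ccccc1)(c1ccccc1)C(C)(C)C)=C\[C@H]1O[C@H]1[C@]1(C)O[C@@H]1C=O | intermediate
28 | macrocyclic hydroxy acid: (2R,3R,4R,5R,6S,7S,8S,9S), 6α-OH, 7β-(1-carboxyvinyl), 2α,3α:4β,5β-diepoxide, 8β-OPMB, 9α-OTBS, 14-OTBDPS, 1(10)Z | C=C(C(=O)O)[C@@H]1[C@H](OCc2ccc(OC)cc2)[C@@H](O[Si](C)(C)C(C)(C)C)/C(CO[Si](c2ccccc2)(c2ccccc2)C(C)(C)C)=C\[C@H]2O[C@H]2[C@]2(C)O[C@@H]2[C@H]1O | intermediate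
29 | lactone: (2R,3R,4R,5R,6S,7R,8S,9S), 6α,12-olide (trans-fused), 2α,3α:4β,5β-diepoxide, 8β-OPMB, 9α-OTBS, 14-OTBDPS, 1(10)Z | C=C1C(=O)O[C@H]2[C@H]1[C@H](OCc1ccc(OC)cc1)[C@@H](O[Si](C)(C)C(C)(C)C)/C(CO[Si](c1ccccc1)(c1ccccc1)C(C)(C)C)=C\[C@H]1O[C@H]1[C@]1(C)O[C@H]21 | intermediate
30 | angelic acid, (Z)-2-methylbut-2-enoic acid | C/C=C(/C)C(=O)O | starting material
31 | (Z)-2-methylbut-2-en-1-ol | C/C=C(/C)CO | intermediate
32 | [(2S,3R)-2,3-dimethyloxiran-2-yl]methanol | OC[C@]1(C)O[C@@H]1C | intermediate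
33 | (2R,3R)-2,3-dimethyloxirane-2-carboxylic acid | OC(=O)[C@]1(C)O[C@@H]1C | intermediate
34 | C8 alcohol: 29 with 8β-OH (other stereocentres as in 29) | C=C1C(=O)O[C@H]2[C@H]1[C@H](O)[C@@H](O[Si](C)(C)C(C)(C)C)/C(CO[Si](c1ccccc1)(c1ccccc1)C(C)(C)C)=C\[C@H]1O[C@H]1[C@]1(C)O[C@H]21 | intermediate
35 | mixed anhydride of 33 and 2,4,6-trichlorobenzoic acid (not isolated) | O=C(OC(=O)[C@]1(C)O[C@@H]1C)c1c(Cl)cc(Cl)cc1Cl | intermediate
36 | C8 epoxyangelate: 8β-O-[(2R,3R)-2,3-dimethyloxirane-2-carbonyl], 9α-OTBS, 14-OTBDPS (ring stereocentres as in 29) | C=C1C(=O)O[C@H]2[C@H]1[C@H](OC(=O)[C@]1(C)O[C@@H]1C)[C@@H](O[Si](C)(C)C(C)(C)C)/C(CO[Si](c1ccccc1)(c1ccccc1)C(C)(C)C)=C\[C@H]1O[C@H]1[C@]1(C)O[C@H]21 | intermediate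
37 | diol: 36 with 9α-OH and 14-OH | C=C1C(=O)O[C@H]2[C@H]1[C@H](OC(=O)[C@]1(C)O[C@@H]1C)[C@@H](O)/C(CO)=C\[C@H]1O[C@H]1[C@]1(C)O[C@H]21 | intermediate
38 | enal: 37 with C14 aldehyde, 1(10)E | C=C1C(=O)O[C@H]2[C@H]1[C@H](OC(=O)[C@]1(C)O[C@@H]1C)[C@@H](O)/C(C=O)=C\[C@H]1O[C@H]1[C@]1(C)O[C@H]21 | intermediate
39 | acetate enal: 9α-OAc, C14 aldehyde | C=C1C(=O)O[C@H]2[C@H]1[C@H](OC(=O)[C@]1(C)O[C@@H]1C)[C@@H](OC(C)=O)/C(C=O)=C\[C@H]1O[C@H]1[C@]1(C)O[C@H]21 | intermediate
40 | target: (2R,3R,4R,5R,6S,7R,8S,9S), 1(10)E, 8β-O-[(2R,3R)-2,3-dimethyloxirane-2-carbonyl], 9α-OAc, 14-oic acid | C=C1C(=O)O[C@H]2[C@H]1[C@H](OC(=O)[C@]1(C)O[C@@H]1C)[C@@H](OC(C)=O)/C(C(=O)O)=C\[C@H]1O[C@H]1[C@]1(C)O[C@H]21 | target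

**Totals**

Total steps: 30. Longest linear sequence: 22 steps (steps 1–9, 15–21, 25–30). Steps 10–14 (aldehyde 19) and 22–24 (acid 33) are side branches.

**Steps most likely to fail**

1. Step 20 (Proposed new method). What may go wrong: insertion of zerovalent nickel into the allylic C2–C3 epoxide instead of coupling with the allene, oligomerisation in place of ten-membered ring closure, or addition to the wrong aldehyde face. Fallback with known chemistry (sets out from 18 and 13, returns at 29): the C11–C12 bond is put in beforehand as an acrylate ester and only C6–C7 is made in the ring closure, by the intramolecular Nozaki–Hiyama–Kishi (Barbier-type) allylation with divalent chromium that is established for ten-membered germacranolide rings. Alcohol 18 is silylated (TBSCl, imidazole) to silyl ether F1. Ozonolysis of the allene (O3, then PPh3) gives aldehyde F2. A Morita–Baylis–Hillman reaction with methyl acrylate (DABCO) gives hydroxy acrylate F3. N-Chlorosuccinimide/Me2S converts it with allylic transposition into (Z)-allylic chloride F4. HF·pyridine gives primary alcohol F5 and Dess–Martin oxidation gives aldehyde F6. Under the conditions of step 15, 21 (from 13) adds to F6 to give allylic alcohol F7. The conditions of steps 16 to 19 then give silyl ether F8, primary alcohol F9, diepoxy alcohol F10 and aldehyde F11. CrCl2 with LiI in THF/DMF at high dilution should close the ring to hydroxy ester F12, which lactonises (DMAP, toluene) to 29.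

2. Step 15. What may go wrong: loss of chelation control at C9, base-induced isomerisation of the allenyl aldehyde to a conjugated dienal, or bromide opening of the epoxide by the magnesium salt. Fallback (sets out from 13 and 19, returns at 22): a Nozaki–Hiyama–Kishi coupling (CrCl2, cat. NiCl2, DMSO, rt) joins 13 and 19 under non-basic conditions. It is expected to favour the Felkin product, the C9 epimer F13, beside some 22. F13 is inverted by a Mitsunobu reaction (4-nitrobenzoic acid, PPh3, DIAD) to 4-nitrobenzoate F14, and K2CO3/MeOH releases 22.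

3. Step 26. What may go wrong: very slow acylation of the C8 hydroxyl, which is flanked by the ring fusion and the bulky C9 silyl ether, with competing opening of the epoxy acid or acyl scrambling. Fallback (sets out from 29, returns at 39): the bulky ester is introduced last, next to a small acetate instead of a silyl ether. TBAF/AcOH on 29 gives PMB diol F15. TEMPO/PhI(OAc)2 gives enal F16. Ac2O/pyridine gives acetate F17. DDQ gives C8 alcohol F18. Yamaguchi esterification of F18 with 33 (through 35) gives 39.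

**Further compounds**

F1 | step 20 | silyl ether, (S)-tert-butyl{[2-[(4-methoxybenzyl)oxy]penta-3,4-dien-1-yl]oxy}dimethylsilane | CC(C)(C)[Si](C)(C)OC[C@@H](OCc1ccc(OC)cc1)C=C=C
F2 | step 20 | aldehyde, (R)-3-[(tert-butyldimethylsilyl)oxy]-2-[(4-methoxybenzyl)oxy]propanal | CC(C)(C)[Si](C)(C)OC[C@@H](OCc1ccc(OC)cc1)C=O
F3 | step 20 | hydroxy acrylate, Morita–Baylis–Hillman adduct of F2 and methyl acrylate (C7 epimers) | C=C(C(=O)OC)C(O)[C@H](OCc1ccc(OC)cc1)CO[Si](C)(C)C(C)(C)C
F4 | step 20 | (Z)-allylic chloride, methyl (S,Z)-5-[(tert-butyldimethylsilyl)oxy]-2-(chloromethyl)-4-[(4-methoxybenzyl)oxy]pent-2-enoate | COC(=O)/C(CCl)=C/[C@H](OCc1ccc(OC)cc1)CO[Si](C)(C)C(C)(C)C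
F5 | step 20 | primary alcohol, F4 without the silyl group | COC(=O)/C(CCl)=C/[C@H](OCc1ccc(OC)cc1)CO
F6 | step 20 | aldehyde, methyl (Z)-2-(chloromethyl)-4-[(4-methoxybenzyl)oxy]-5-oxopent-2-enoate | COC(=O)/C(CCl)=C/[C@H](OCc1ccc(OC)cc1)C=O
F7 | step 20 | allylic alcohol, analogue of 22 with the (Z)-2-(chloromethyl)acrylate in place of the allene | COC(=O)/C(CCl)=C/[C@H](OCc1ccc(OC)cc1)[C@@H](O)/C(CO[Si](c1ccccc1)(c1ccccc1)C(C)(C)C)=C\[C@H]1O[C@H]1/C(C)=C\CO[Si](C)(C)C(C)(C)C
F8 | step 20 | silyl ether, 9-O-TBS ether of F7 | COC(=O)/C(CCl)=C/[C@H](OCc1ccc(OC)cc1)[C@@H](O[Si](C)(C)C(C)(C)C)/C(CO[Si](c1ccccc1)(c1ccccc1)C(C)(C)C)=C\[C@H]1O[C@H]1/C(C)=C\CO[Si](C)(C)C(C)(C)C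
F9 | step 20 | primary alcohol, F8 with free C6 hydroxyl | COC(=O)/C(CCl)=C/[C@H](OCc1ccc(OC)cc1)[C@@H](O[Si](C)(C)C(C)(C)C)/C(CO[Si](c1ccccc1)(c1ccccc1)C(C)(C)C)=C\[C@H]1O[C@H]1/C(C)=C\CO
F10 | step 20 | diepoxy alcohol, 4,5-cis-epoxide of F9 | COC(=O)/C(CCl)=C/[C@H](OCc1ccc(OC)cc1)[C@@H](O[Si](C)(C)C(C)(C)C)/C(CO[Si](c1ccccc1)(c1ccccc1)C(C)(C)C)=C\[C@H]1O[C@H]1[C@]1(C)O[C@@H]1CO
F11 | step 20 | aldehyde, C6 aldehyde of F10 | COC(=O)/C(CCl)=C/[C@H](OCc1ccc(OC)cc1)[C@@H](O[Si](C)(C)C(C)(C)C)/C(CO[Si](c1ccccc1)(c1ccccc1)C(C)(C)C)=C\[C@H]1O[C@H]1[C@]1(C)O[C@@H]1C=O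
F12 | step 20 | hydroxy ester, methyl ester of 28 | COC(=O)C(=C)[C@@H]1[C@H](OCc2ccc(OC)cc2)[C@@H](O[Si](C)(C)C(C)(C)C)/C(CO[Si](c2ccccc2)(c2ccccc2)C(C)(C)C)=C\[C@H]2O[C@H]2[C@]2(C)O[C@@H]2[C@H]1O
F13 | step 15 | C9 epimer of 22 | C=C=C[C@H](OCc1ccc(OC)cc1)[C@H](O)/C(CO[Si](c1ccccc1)(c1ccccc1)C(C)(C)C)=C\[C@H]1O[C@H]1/C(C)=C\CO[Si](C)(C)C(C)(C)C
F14 | step 15 | 4-nitrobenzoate of 22 | C=C=C[C@H](OCc1ccc(OC)cc1)[C@@H](OC(=O)c1ccc(cc1)[N+](=O)[O-])/C(CO[Si](c1ccccc1)(c1ccccc1)C(C)(C)C)=C\[C@H]1O[C@H]1/C(C)=C\CO[Si](C)(C)C(C)(C)C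
F15 | step 26 | PMB diol, 29 with free C9 and C14 hydroxyls | C=C1C(=O)O[C@H]2[C@H]1[C@H](OCc1ccc(OC)cc1)[C@@H](O)/C(CO)=C\[C@H]1O[C@H]1[C@]1(C)O[C@H]21
F16 | step 26 | enal, C14 aldehyde of F15 | C=C1C(=O)O[C@H]2[C@H]1[C@H](OCc1ccc(OC)cc1)[C@@H](O)/C(C=O)=C\[C@H]1O[C@H]1[C@]1(C)O[C@H]21
F17 | step 26 | acetate, 9-O-acetyl derivative of F16 | C=C1C(=O)O[C@H]2[C@H]1[C@H](OCc1ccc(OC)cc1)[C@@H](OC(C)=O)/C(C=O)=C\[C@H]1O[C@H]1[C@]1(C)O[C@H]21
F18 | step 26 | C8 alcohol, F17 without the PMB group | C=C1C(=O)O[C@H]2[C@H]1[C@H](O)[C@@H](OC(C)=O)/C(C=O)=C\[C@H]1O[C@H]1[C@]1(C)O[C@H]21
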